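**Retrosynthetic overview**

1. The strategy rests on the lactone ring (O1–C2–C3–C4–C4a–C8a): C3 is a CH2 between the carbonyl C2 and the doubly benzylic C4. The C3–C4 bond is therefore cut back to a carbene carbon on a diazoacetate at O1 and a C–H bond of a benzyl group on C4a.
2. The C6 prenyl group is put on last, at the only free carbon of ring A, through the 5-O-(1,1-dimethylallyl) ether and an aromatic Claisen shift. No alkene or alkyne is therefore present in the carbene step.
3. The aryl diazoacetate comes from 2,4,6-trihydroxybenzophenone by C-benzylation, bis-MOM protection, bromoacetylation and diazo formation with N,N'-ditosylhydrazine.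
4. Ring order: ring A and both phenyl rings are bought; the lactone ring is the only ring made, in step 5.

Key step: step 5

Assumption: the target is (4R). The sense of induction of a dirhodium carboxamidate in a six-membered closure cannot be taken over from the five-membered cases. Rh2(4S-MPPIM)4 is written, and its mirror image Rh2(4R-MPPIM)4 is used instead if the (4S) lactone proves to be favoured.

**Route**

Step 1
Reactants: 1 2,4,6-trihydroxybenzophenone; 2 benzyl bromide
Product: 3 (3-benzyl-2,4,6-trihydroxyphenyl)(phenyl)methanone
Conditions: 10% aq KOH, 0 °C to rt, N2; 2 in slight deficit (0.95 equiv)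
Reagents that add atoms: none
Why: Nuclear C-alkylation of an acylphloroglucinol phenoxide with a benzylic halide in water, where the hydrogen-bonded oxygens leave carbon as the nucleophilic site, puts the benzyl group on one of the two equivalent free ring carbons, and the deficit of 2 holds back a second benzylation.

Step 2
Reactants: 3 (3-benzyl-2,4,6-trihydroxyphenyl)(phenyl)methanone
Product: 4 (3-benzyl-2-hydroxy-4,6-bis(methoxymethoxy)phenyl)(phenyl)methanone
Conditions: MOMCl (2.1 equiv), i-Pr2NEt (2.5 equiv), CH2Cl2, 0 °C
Reagents that add atoms: chloromethyl methyl ether, COCCl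
Why: Williamson-type acetal ether formation should take the para hydroxyl (most acidic) and then the ortho hydroxyl that has only H beside it, while the hydroxyl wedged between benzoyl and benzyl stays free as the hydrogen-bonded chelate of the ketone; any regioisomer is removed by chromatography.

Step 3
Reactants: 4 (3-benzyl-2-hydroxy-4,6-bis(methoxymethoxy)phenyl)(phenyl)methanone; 5 bromoacetyl bromide
Product: 6 2-benzoyl-6-benzyl-3,5-bis(methoxymethoxy)phenyl bromoacetate
Conditions: pyridine (2 equiv), CH2Cl2, 0 °C; 5 (1.5 equiv) added last
Reagents that add atoms: none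
Why: O-acylation of the phenol by the acyl bromide end of 5, which is far more electrophilic than its alkyl bromide end, with pyridine as acyl-transfer agent and acid scavenger so that the MOM ethers are not exposed to HBr.

Step 4
Reactants: 6 2-benzoyl-6-benzyl-3,5-bis(methoxymethoxy)phenyl bromoacetate
Product: 9 2-benzoyl-6-benzyl-3,5-bis(methoxymethoxy)phenyl diazoacetate, via N-alkylated ditosylhydrazine 7 (not isolated), via glyoxylate tosylhydrazone 8 (not isolated)
Conditions: TsNHNHTs (2 equiv), DBU (5 equiv), THF, 0 °C, short reaction time, dark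
Reagents that add atoms: N,N'-ditosylhydrazine, Cc1ccc(cc1)S(=O)(=O)NNS(=O)(=O)c1ccc(C)cc1
Why: Diazo formation from a bromoacetate with N,N'-ditosylhydrazine proceeds by SN2 N-alkylation and two base-induced losses of p-toluenesulfinate (the second of Bamford–Stevens type) at 0 °C, mild enough for an aryl ester that is in addition shielded by its two ortho substituents.

Step 5
Reactants: 9 2-benzoyl-6-benzyl-3,5-bis(methoxymethoxy)phenyl diazoacetate
Product: 10 (4R)-8-benzoyl-5,7-bis(methoxymethoxy)-4-phenylchroman-2-one
Conditions: Rh2(4S-MPPIM)4 (1 mol%; the divalent-rhodium dimer with four methyl (4S)-2-oxo-1-(3-phenylpropanoyl)imidazolidine-4-carboxylate ligands), CH2Cl2, reflux, 9 added over 6 h by syringe pump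
Reagents that add atoms: none
Why: Proposed new method: loss of N2 from 9 at the dirhodium core gives an electrophilic rhodium carbene at the future C3, which inserts into one C–H bond of the ortho benzyl CH2 through a three-centre, hydride-transfer-like transition state and forms C3–C4 in a single event. The closest known reaction is the dirhodium-carboxamidate-catalysed enantioselective intramolecular C–H insertion of alkyl diazoacetates, which gives γ-butyrolactones; an aryl diazoacetate closing a six-membered lactone onto a diarylmethane C–H bond has no direct precedent. The lactone ring (O1–C2–C3–C4–C4a–C8a) closes six-membered by 1,6-C–H insertion, because the atom a five-membered closure would need is the fully substituted aryl carbon C4a, which carries no hydrogen. C4 is the only stereocentre and is set by the catalyst: the chiral carboxamidate ligands around the carbene choose between the two enantiotopic benzylic hydrogens of an achiral substrate. The step needs site selectivity (benzylic insertion over aromatic substitution, aromatic cycloaddition and attack on oxygen) and enantioselectivity; both positions ortho to the ester oxygen are substituted, the MOM acetal C–H bonds and both phenyl rings lie out of reach of the two-atom tether, the C4–H bonds are doubly benzylic and activated by the trioxygenated ring A, and the weakly electrophilic carboxamidate carbene is the one least prone to irreversible capture by the C8 ketone oxygen as a seven-membered carbonyl ylide, the main competing path. Slow addition keeps the diazo concentration low and suppresses carbene dimerisation.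

Step 6
Reactants: 10 (4R)-8-benzoyl-5,7-bis(methoxymethoxy)-4-phenylchroman-2-one
Product: 11 (4R)-8-benzoyl-5,7-dihydroxy-4-phenylchroman-2-one
Conditions: 3 M aq HCl, THF, 40 °C
Reagents that add atoms: none
Why: Acid hydrolysis of the two MOM acetals in the presence of water, which traps the methoxymethyl cation before it can alkylate C6, leaves the aryl lactone closed (acid favours lactonisation) and C4 untouched because it is not enolisable.

Step 7
Reactants: 11 (4R)-8-benzoyl-5,7-dihydroxy-4-phenylchroman-2-one; 12 3-chloro-3-methylbut-1-yne
Product: 13 (4R)-8-benzoyl-7-hydroxy-5-[(2-methylbut-3-yn-2-yl)oxy]-4-phenylchroman-2-one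
Conditions: 12 (1.2 equiv), DBU (1.3 equiv), CuCl2·2H2O (1 mol%), dry MeCN, 0 °C
Reagents that add atoms: none
Why: Copper-catalysed propargylic substitution of a phenoxide on a tertiary propargyl chloride forms the aryl 1,1-dimethylpropargyl ether at the 5-hydroxyl, which is para to the benzoyl group and so the more acidic one, while the 7-hydroxyl is held in a hydrogen bond to the ketone; an ether on O7 would in any case deliver its allyl group to the same carbon C6 in step 9.

Step 8
Reactants: 13 (4R)-8-benzoyl-7-hydroxy-5-[(2-methylbut-3-yn-2-yl)oxy]-4-phenylchroman-2-one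
Product: 14 (4R)-8-benzoyl-7-hydroxy-5-[(2-methylbut-3-en-2-yl)oxy]-4-phenylchroman-2-one
Conditions: H2 (1 atm), Lindlar catalyst (Pd/CaCO3 poisoned with Pb(OAc)2), quinoline, EtOAc, rt
Reagents that add atoms: none
Why: Lindlar semihydrogenation of the terminal alkyne stops at the vinyl group and is run at room temperature before any heating, so the propargyl ether cannot cyclise to a chromene and the diaryl ketone and lactone are not reduced.

Step 9
Reactants: 14 (4R)-8-benzoyl-7-hydroxy-5-[(2-methylbut-3-en-2-yl)oxy]-4-phenylchroman-2-one
Product: 16 (4R)-8-benzoyl-5,7-dihydroxy-6-(3-methylbut-2-en-1-yl)-4-phenylchroman-2-one, via dienone 15 (not isolated)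
Conditions: toluene, 110 °C, N2
Reagents that add atoms: none
Why: Aromatic Claisen rearrangement of the 1,1-dimethylallyl aryl ether goes to C6, the only ortho position carrying hydrogen (C4a is blocked), which inverts the allyl unit to the 3-methylbut-2-enyl group, and tautomerisation of the dienone restores ring A without touching C4.

**Compound list**

1 | 2,4,6-trihydroxybenzophenone | O=C(c1ccccc1)c1c(O)cc(O)cc1O | starting material
2 | benzyl bromide | BrCc1ccccc1 | starting material
3 | (3-benzyl-2,4,6-trihydroxyphenyl)(phenyl)methanone | O=C(c1ccccc1)c1c(O)cc(O)c(Cc2ccccc2)c1O | intermediate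
4 | (3-benzyl-2-hydroxy-4,6-bis(methoxymethoxy)phenyl)(phenyl)methanone | COCOc1cc(OCOC)c(C(=O)c2ccccc2)c(O)c1Cc1ccccc1 | intermediate
5 | bromoacetyl bromide | BrCC(Br)=O | starting material
6 | 2-benzoyl-6-benzyl-3,5-bis(methoxymethoxy)phenyl bromoacetate | BrCC(=O)Oc1c(Cc2ccccc2)c(OCOC)cc(OCOC)c1C(=O)c1ccccc1 | intermediate
7 | 2-benzoyl-6-benzyl-3,5-bis(methoxymethoxy)phenyl 2-[1,2-bis(p-toluenesulfonyl)hydrazinyl]acetate (not isolated) | Cc1ccc(cc1)S(=O)(=O)NN(CC(=O)Oc1c(Cc2ccccc2)c(OCOC)cc(OCOC)c1C(=O)c1ccccc1)S(=O)(=O)c1ccc(C)cc1 | intermediate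
8 | 2-benzoyl-6-benzyl-3,5-bis(methoxymethoxy)phenyl 2-(p-toluenesulfonylhydrazono)acetate (not isolated) | Cc1ccc(cc1)S(=O)(=O)NN=CC(=O)Oc1c(Cc2ccccc2)c(OCOC)cc(OCOC)c1C(=O)c1ccccc1 | intermediate
9 | 2-benzoyl-6-benzyl-3,5-bis(methoxymethoxy)phenyl diazoacetate | [N-]=[N+]=CC(=O)Oc1c(Cc2ccccc2)c(OCOC)cc(OCOC)c1C(=O)c1ccccc1 | intermediate
10 | (4R)-8-benzoyl-5,7-bis(methoxymethoxy)-4-phenylchroman-2-one | COCOc1cc(OCOC)c(C(=O)c2ccccc2)c2c1[C@@H](c1ccccc1)CC(=O)O2 | intermediate
11 | (4R)-8-benzoyl-5,7-dihydroxy-4-phenylchroman-2-one | Oc1cc(O)c(C(=O)c2ccccc2)c2c1[C@@H](c1ccccc1)CC(=O)O2 | intermediate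
12 | 3-chloro-3-methylbut-1-yne | C#CC(C)(C)Cl | starting material
13 | (4R)-8-benzoyl-7-hydroxy-5-[(2-methylbut-3-yn-2-yl)oxy]-4-phenylchroman-2-one | C#CC(C)(C)Oc1cc(O)c(C(=O)c2ccccc2)c2c1[C@@H](c1ccccc1)CC(=O)O2 | intermediate
14 | (4R)-8-benzoyl-7-hydroxy-5-[(2-methylbut-3-en-2-yl)oxy]-4-phenylchroman-2-one | C=CC(C)(C)Oc1cc(O)c(C(=O)c2ccccc2)c2c1[C@@H](c1ccccc1)CC(=O)O2 | intermediate
15 | (4R)-8-benzoyl-7-hydroxy-6-(3-methylbut-2-en-1-yl)-4-phenyl-3,4-dihydro-2H-chromene-2,5(6H)-dione, C6 unassigned (not isolated) | CC(C)=CCC1C(O)=C(C(=O)c2ccccc2)C2=C(C1=O)[C@@H](c1ccccc1)CC(=O)O2 | intermediate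
16 | (4R)-8-benzoyl-5,7-dihydroxy-6-(3-methylbut-2-en-1-yl)-4-phenylchroman-2-one | CC(C)=CCc1c(O)c(C(=O)c2ccccc2)c2c(c1O)[C@@H](c1ccccc1)CC(=O)O2 | target

**Step count and risks**

Total steps: 9. Longest linear sequence: 9 steps (1 to 16).

Steps most likely to fail:

Step 5 (key step). The carbene may be captured by the C8 ketone oxygen as a carbonyl ylide or lost to dimerisation, the six-membered insertion may be slow, or the two enantiotopic benzylic hydrogens may be poorly told apart. The fallback builds C4 by a Hayashi–Miyaura addition, all by known chemistry, and sets out from compound 1. MOMCl (2.1 equiv) with i-Pr2NEt protects the para hydroxyl and one of the two equivalent ortho hydroxyls to give (2-hydroxy-4,6-bis(methoxymethoxy)phenyl)(phenyl)methanone F1. Esterification of the remaining phenol with propiolic acid (DCC, CH2Cl2, −20 °C) gives 2-benzoyl-3,5-bis(methoxymethoxy)phenyl prop-2-ynoate F2. Cationic gold (Ph3PAuCl/AgOTf, 1,2-dichloroethane, rt) then brings about intramolecular hydroarylation at the only free carbon ortho to the ester oxygen and gives 8-benzoyl-5,7-bis(methoxymethoxy)-2H-chromen-2-one F3. Rhodium-catalysed asymmetric conjugate addition of phenylboronic acid (Rh(acac)(C2H4)2, (R)-SEGPHOS, dioxane/H2O, 60 °C) gives compound 10, where the route is rejoined at step 6. The ligand enantiomer that delivers (4R) is kept.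

Step 2. Site selectivity between the two ketone-flanking hydroxyls may be poor, with the second MOM group going onto the hydroxyl between benzoyl and benzyl. The fallback removes the choice by symmetry and sets out from compound 1. Friedel–Crafts benzoylation (PhCOCl, AlCl3, PhNO2, 60 °C) gives (2,4,6-trihydroxy-1,3-phenylene)bis(phenylmethanone) F4. MOMCl/i-Pr2NEt protects the two equivalent outer hydroxyls and leaves the one between the two benzoyl groups, giving [2-hydroxy-4,6-bis(methoxymethoxy)-1,3-phenylene]bis(phenylmethanone) F5. Ethyl chloroformate/Et3N (THF, 0 °C) turns that phenol into 2,6-dibenzoyl-3,5-bis(methoxymethoxy)phenyl ethyl carbonate F6. NaBH4 in THF/H2O at 0 °C then reduces one ketone; the alkoxide takes over the carbonate and leaves as an ortho-quinone methide forms, and hydride addition gives the benzyl group. This is the known deoxygenation of ortho-acylphenols through their carbonates. The two ketones are equivalent and only one carbonate is present, so the product is compound 4, where the route is rejoined at step 3.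

Step 7. The tertiary propargyl ether may fail to form at the hindered hydroxyl peri to the C4 phenyl group, or the base may open the aryl lactone. The fallback leaves the ether–Claisen sequence and sets out from compound 11. Direct Friedel–Crafts prenylation with 2-methylbut-3-en-2-ol and BF3·OEt2 in dioxane at rt attacks C6, the only unsubstituted carbon of ring A and flanked by two hydroxyls. It gives compound 16 directly, replacing steps 7 to 9, and is stopped early to avoid acid cyclisation to a chroman.

**Further compounds**

F1 | step 5 | (2-hydroxy-4,6-bis(methoxymethoxy)phenyl)(phenyl)methanone | COCOc1cc(O)c(C(=O)c2ccccc2)c(OCOC)c1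
F2 | step 5 | 2-benzoyl-3,5-bis(methoxymethoxy)phenyl prop-2-ynoate | C#CC(=O)Oc1cc(OCOC)cc(OCOC)c1C(=O)c1ccccc1
F3 | step 5 | 8-benzoyl-5,7-bis(methoxymethoxy)-2H-chromen-2-one | COCOc1cc(OCOC)c(C(=O)c2ccccc2)c2oc(=O)ccc12
F4 | step 2 | (2,4,6-trihydroxy-1,3-phenylene)bis(phenylmethanone) | O=C(c1ccccc1)c1c(O)cc(O)c(C(=O)c2ccccc2)c1O
F5 | step 2 | [2-hydroxy-4,6-bis(methoxymethoxy)-1,3-phenylene]bis(phenylmethanone) | COCOc1cc(OCOC)c(C(=O)c2ccccc2)c(O)c1C(=O)c1ccccc1
F6 | step 2 | 2,6-dibenzoyl-3,5-bis(methoxymethoxy)phenyl ethyl carbonate | CCOC(=O)Oc1c(C(=O)c2ccccc2)c(OCOC)cc(OCOC)c1C(=O)c1ccccc1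
F0 | step 7 | none | none
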